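**Retrosynthetic overview**

1. Target 18 ⇐ macrocyclic enone 17 by catalyst-controlled CBS reduction of the C3 ketone.
2. 17 ⇐ seco acetate / enol silane 15 by a new macrocyclising organocatalytic SN2'–SN2' allylic alkylation (C1–C2 bond, sets C1; the 14-membered ring is formed last).
3. 15 ⇐ lactol 8 by alkenylalane addition (Morita–Baylis–Hillman-type adduct), acetylation, cross-metathesis to the E-enone and silylation.
4. 8 ⇐ achiral trienal 6 by Shi bis-epoxidation and a carbonyl-initiated epoxide-opening cascade (sets C7, C8, C11, C12; forms the oxolane first, with the lactol as a temporary second ring).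
5. 6 ⇐ (2E,6E)-farnesyl bromide + vinylmagnesium bromide, then excision of the terminal isopropylidene.

Numbering note: C1–C20 are cembrane locants of the target (C1 bears the acrylate, C3 the allylic OH, C7 the acetate, C8/C11 the ether bridge, C12 the tertiary OH); the same locants are used for these carbons in acyclic intermediates.

Assumption: the facial preference of the cinchona catalyst in the new step 9 cannot be read from precedent; whichever pseudoenantiomer delivers the 1S ring is used.

**Route**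

Step 1
Reactants: 1 (2E,6E)-farnesyl bromide; 2 vinylmagnesium bromide
Product: 3 (4E,8E)-5,9,13-trimethyltetradeca-1,4,8,12-tetraene
Conditions: CH2=CHMgBr (1.5 equiv), CuI (10 mol%), THF, −30 to 0 °C
Reagents that add atoms: none
Why: Copper-catalysed Grignard cross-coupling of a primary allylic bromide is α-selective and keeps the 2E geometry, giving the skipped diene without any stereocentre.

Step 2
Reactants: 3 (4E,8E)-5,9,13-trimethyltetradeca-1,4,8,12-tetraene
Product: 5 2,2-dimethyl-3-[(3E,7E)-3,7-dimethylundeca-3,7,10-trien-1-yl]oxirane (racemic), via bromohydrin 4 (not isolated)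
Conditions: NBS (1.1 equiv), THF/H2O 4:1, 0 °C; then K2CO3, MeOH, 23 °C
Reagents that add atoms: water, O (epoxide oxygen); N-bromosuccinimide, O=C1CCC(=O)N1Br (its bromine sits only in 4 and is lost on ring closure)
Why: Van Tamelen terminal-selective bromohydrin formation on the coiled polyene followed by intramolecular Williamson closure marks only the isopropylidene alkene, and the racemic centre is excised in step 3.

Step 3
Reactants: 5 2,2-dimethyl-3-[(3E,7E)-3,7-dimethylundeca-3,7,10-trien-1-yl]oxirane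
Product: 6 (4E,8E)-4,8-dimethyldodeca-4,8,11-trienal
Conditions: H5IO6 (1.2 equiv), THF/Et2O, 0 °C
Reagents that add atoms: none
Why: Periodic acid opens the trisubstituted epoxide and cleaves the resulting glycol (Malaprade-type cleavage) to the achiral aldehyde and acetone while the three remaining alkenes are inert.

Step 4
Reactants: 6 (4E,8E)-4,8-dimethyldodeca-4,8,11-trienal
Product: 8 (5S)-5-[(2R,5S)-5-[(1R)-1-hydroxybut-3-en-1-yl]-5-methyloxolan-2-yl]-5-methyloxolan-2-ol (anomer mixture), via bis-epoxy aldehyde 7 (not isolated)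
Conditions: D-fructose-derived Shi ketone (0.3 equiv), KHSO5 (as Oxone, 2.8 equiv), K2CO3, Bu4NHSO4 (cat.), MeCN/CH2(OMe)2/aq. Na2B4O7 buffer pH 10.5, 0 °C, 2 h; extract; then HClO4 (5 mol%), THF/H2O 10:1, 0 °C
Reagents that add atoms: potassium peroxymonosulfate, [K+].[O-]S(=O)(=O)OO (two epoxide oxygens); water, O
Why: Shi asymmetric epoxidation (chiral dioxirane, spiro transition state) turns both E-trisubstituted alkenes into R,R-epoxides as the first stereocentres while the vinyl group is left, and the carbonyl-initiated exo epoxide-opening cascade then opens C12 with inversion by the aldehyde hydrate oxygen and C8 with inversion by the freed C11 hydroxyl, giving 7R,8S,11R,12S.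

Step 5
Reactants: 8 lactol (5S)-5-[(2R,5S)-5-[(1R)-1-hydroxybut-3-en-1-yl]-5-methyloxolan-2-yl]-5-methyloxolan-2-ol; 9 methyl propiolate
Product: 11 methyl (6S)-3,6-dihydroxy-6-[(2R,5S)-5-[(1R)-1-hydroxybut-3-en-1-yl]-5-methyloxolan-2-yl]-2-methylideneheptanoate (both C1 carbinol epimers), via alkenylalane 10 (not isolated)
Conditions: iBu2AlH (5 equiv), NMO (5 equiv), THF, 0 °C, then 9 (5 equiv), 1 h; then 8, 0 to 23 °C, 12 h; aq. KNaC4H4O6
Reagents that add atoms: none
Why: Vinylalumination (α-hydroalumination of the propiolate, then addition of the α-(methoxycarbonyl)vinyl alane to the aldehyde tautomer of the aluminium lactolate) gives the Morita–Baylis–Hillman-type alcohol and frees the C12 hydroxyl; the new carbinol forms as both epimers, which step 9 converges.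

Step 6
Reactants: 11 methyl (6S)-3,6-dihydroxy-6-[(2R,5S)-5-[(1R)-1-hydroxybut-3-en-1-yl]-5-methyloxolan-2-yl]-2-methylideneheptanoate
Product: 12 methyl (6S)-3-acetoxy-6-[(2R,5S)-5-[(1R)-1-acetoxybut-3-en-1-yl]-5-methyloxolan-2-yl]-6-hydroxy-2-methylideneheptanoate (both C1 epimers)
Conditions: AcCl (3 equiv), pyridine, CH2Cl2, 0 to 23 °C
Reagents that add atoms: acetyl chloride, CC(Cl)=O (two acetyl groups)
Why: Pyridine-mediated O-acylation esterifies the two secondary alcohols (the C7 acetate of the target and the allylic leaving group at C1) and leaves the tertiary C12 hydroxyl; DMAP is avoided so that no Lewis base ionises the new allylic acetate.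

Step 7
Reactants: 12 methyl (6S)-3-acetoxy-6-[(2R,5S)-5-[(1R)-1-acetoxybut-3-en-1-yl]-5-methyloxolan-2-yl]-6-hydroxy-2-methylideneheptanoate; 13 3-methylbut-3-en-2-one
Product: 14 methyl (6S)-3-acetoxy-6-[(2R,5S)-5-[(1R,3E)-1-acetoxy-4-methyl-5-oxohex-3-en-1-yl]-5-methyloxolan-2-yl]-6-hydroxy-2-methylideneheptanoate
Conditions: second-generation Hoveyda–Grubbs catalyst RuCl2(H2IMes)(=CH-C6H4-2-OiPr) (10 mol%), 13 (10 equiv), CH2Cl2, 40 °C
Reagents that add atoms: none
Why: Olefin cross-metathesis of the terminal alkene with a 1,1-disubstituted enone gives the E-trisubstituted enone under thermodynamic control, and the hindered α-branched acrylate does not take part.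

Step 8
Reactants: 14 methyl (6S)-3-acetoxy-6-[(2R,5S)-5-[(1R,3E)-1-acetoxy-4-methyl-5-oxohex-3-en-1-yl]-5-methyloxolan-2-yl]-6-hydroxy-2-methylideneheptanoate
Product: 15 methyl (6S)-3-acetoxy-6-[(2R,5S)-5-[(1R,3E)-1-acetoxy-4-methyl-5-(trimethylsilyloxy)hexa-3,5-dien-1-yl]-5-methyloxolan-2-yl]-2-methylidene-6-(trimethylsilyloxy)heptanoate
Conditions: Me3SiOTf (2.6 equiv), Et3N (4 equiv), CH2Cl2, −78 to 0 °C; pentane, filtration, no aqueous work-up
Reagents that add atoms: trimethylsilyl trifluoromethanesulfonate, C[Si](C)(C)OS(=O)(=O)C(F)(F)F (two Me3Si groups)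
Why: Soft enolisation of the methyl ketone at its α'-methyl gives the cross-conjugated silyl dienol ether and the same reagent masks the tertiary C12 hydroxyl, while acetates and the acrylate are untouched at low temperature.

Step 9
Reactants: 15 methyl (6S)-3-acetoxy-6-[(2R,5S)-5-[(1R,3E)-1-acetoxy-4-methyl-5-(trimethylsilyloxy)hexa-3,5-dien-1-yl]-5-methyloxolan-2-yl]-2-methylidene-6-(trimethylsilyloxy)heptanoate
Product: 17 methyl (1S,4E,7R,8S,11R,12S)-7-acetoxy-8,11-epoxy-12-hydroxy-3-oxocembra-4,15(17)-dien-16-oate, via silyl ether 16 (not isolated)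
Conditions: (DHQ)2PHAL or (DHQD)2PHAL (30 mol%; the pseudoenantiomer that gives 1S), PhCF3, 2 mM (15 added by syringe pump over 12 h), 40 °C; then 1 M HCl, THF, 0 °C, 10 min
Reagents that add atoms: none
Why: Proposed new method: a macrocyclising, stereoconvergent Lewis-base-catalysed SN2'–SN2' allylic alkylation in which the cinchona amine adds to the acrylate of either C1 epimer and expels acetate to give one chiral allylammonium ion pair, the acetate activates the tethered enol silane (Me3SiOAc leaves) and the ion-paired enolate attacks C1 on the catalyst-defined face, closing the 14-membered ring, setting C1 as S and releasing the amine, with the C12 hydroxyl masked as its silyl ether so it cannot add to the allylammonium ion before mild acid frees it; the closest known reaction type is the intermolecular cinchona- or phosphine-catalysed allylic alkylation of Morita–Baylis–Hillman acetates, carbonates and fluorides with silyloxyfurans and enol silanes, not yet shown for ring closure to a macrocycle or with a cross-conjugated silyl dienol ether.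

Step 10
Reactants: 17 methyl (1S,4E,7R,8S,11R,12S)-7-acetoxy-8,11-epoxy-12-hydroxy-3-oxocembra-4,15(17)-dien-16-oate
Product: 18 methyl (1S,3S,4E,7R,8S,11R,12S)-7-acetoxy-8,11-epoxy-3,12-dihydroxycembra-4,15(17)-dien-16-oate (target)
Conditions: (R)-2-methyl-CBS-oxazaborolidine (1.0 equiv), catecholborane (3 equiv), toluene/CH2Cl2, −78 °C; MeOH, then aq. NaHCO3
Reagents that add atoms: none
Why: Corey–Bakshi–Shibata reduction with the alkenyl group as the large substituent delivers hydride to give the 3S allylic alcohol under catalyst control (1,2-reduction only), and catecholborane at −78 °C spares the acrylate, the acetate and the E-alkene.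

**Compound list**

1 | (2E,6E)-farnesyl bromide, (2E,6E)-1-bromo-3,7,11-trimethyldodeca-2,6,10-triene | BrC/C=C(\C)CC/C=C(\C)CCC=C(C)C | starting material
2 | vinylmagnesium bromide | C=C[Mg]Br | starting material
3 | (4E,8E)-5,9,13-trimethyltetradeca-1,4,8,12-tetraene | C=CC/C=C(\C)CC/C=C(\C)CCC=C(C)C | intermediate
4 | (6E,10E)-3-bromo-2,6,10-trimethyltetradeca-6,10,13-trien-2-ol (racemic, not isolated) | CC(C)(O)C(Br)CC/C(C)=C/CC/C(C)=C/CC=C | intermediate
5 | 2,2-dimethyl-3-[(3E,7E)-3,7-dimethylundeca-3,7,10-trien-1-yl]oxirane (racemic) | CC1(C)OC1CC/C(C)=C/CC/C(C)=C/CC=C | intermediate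
6 | (4E,8E)-4,8-dimethyldodeca-4,8,11-trienal | O=CCC/C(C)=C/CC/C(C)=C/CC=C | intermediate
7 | (4R,5R,8R,9R)-4,5:8,9-diepoxy-4,8-dimethyldodec-11-enal (not isolated) | O=CCC[C@@]1(C)O[C@@H]1CC[C@@]1(C)O[C@@H]1CC=C | intermediate
8 | (5S)-5-[(2R,5S)-5-[(1R)-1-hydroxybut-3-en-1-yl]-5-methyloxolan-2-yl]-5-methyloxolan-2-ol (anomer mixture) | OC1CC[C@](C)(O1)[C@H]2CC[C@](C)(O2)[C@H](O)CC=C | intermediate
9 | methyl propiolate | C#CC(=O)OC | starting material
10 | methyl 2-(diisobutylalumanyl)prop-2-enoate (made in the flask, not isolated) | C=C(C(=O)OC)[Al](CC(C)C)CC(C)C | intermediate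
11 | methyl (6S)-3,6-dihydroxy-6-[(2R,5S)-5-[(1R)-1-hydroxybut-3-en-1-yl]-5-methyloxolan-2-yl]-2-methylideneheptanoate (both epimers at C3 of the heptanoate, cembrane C1) | C=C(C(=O)OC)C(O)CC[C@](C)(O)[C@H]1CC[C@](C)(O1)[C@H](O)CC=C | intermediate
12 | methyl (6S)-3-acetoxy-6-[(2R,5S)-5-[(1R)-1-acetoxybut-3-en-1-yl]-5-methyloxolan-2-yl]-6-hydroxy-2-methylideneheptanoate (both C3 epimers) | C=C(C(=O)OC)C(OC(C)=O)CC[C@](C)(O)[C@H]1CC[C@](C)(O1)[C@H](OC(C)=O)CC=C | intermediate
13 | 3-methylbut-3-en-2-one | CC(=O)C(C)=C | starting material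
14 | methyl (6S)-3-acetoxy-6-[(2R,5S)-5-[(1R,3E)-1-acetoxy-4-methyl-5-oxohex-3-en-1-yl]-5-methyloxolan-2-yl]-6-hydroxy-2-methylideneheptanoate (both C3 epimers) | C=C(C(=O)OC)C(OC(C)=O)CC[C@](C)(O)[C@H]1CC[C@](C)(O1)[C@H](OC(C)=O)C/C=C(\C)C(C)=O | intermediate
15 | methyl (6S)-3-acetoxy-6-[(2R,5S)-5-[(1R,3E)-1-acetoxy-4-methyl-5-(trimethylsilyloxy)hexa-3,5-dien-1-yl]-5-methyloxolan-2-yl]-2-methylidene-6-(trimethylsilyloxy)heptanoate (both C3 epimers) | C=C(C(=O)OC)C(OC(C)=O)CC[C@](C)(O[Si](C)(C)C)[C@H]1CC[C@](C)(O1)[C@H](OC(C)=O)C/C=C(\C)C(=C)O[Si](C)(C)C | intermediate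
16 | methyl (1S,4E,7R,8S,11R,12S)-7-acetoxy-8,11-epoxy-3-oxo-12-(trimethylsilyloxy)cembra-4,15(17)-dien-16-oate (not isolated) | C=C(C(=O)OC)[C@H]1CC[C@](C)(O[Si](C)(C)C)[C@H]2CC[C@](C)(O2)[C@H](OC(C)=O)C/C=C(\C)C(=O)C1 | intermediate
17 | methyl (1S,4E,7R,8S,11R,12S)-7-acetoxy-8,11-epoxy-12-hydroxy-3-oxocembra-4,15(17)-dien-16-oate | C=C(C(=O)OC)[C@H]1CC[C@](C)(O)[C@H]2CC[C@](C)(O2)[C@H](OC(C)=O)C/C=C(\C)C(=O)C1 | intermediate
18 | methyl (1S,3S,4E,7R,8S,11R,12S)-7-acetoxy-8,11-epoxy-3,12-dihydroxycembra-4,15(17)-dien-16-oate (CNP0266699.4) | C=C(C(=O)OC)[C@H]1CC[C@](C)(O)[C@H]2CC[C@](C)(O2)[C@H](OC(C)=O)C/C=C(\C)[C@@H](O)C1 | target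

**Step count and risks**

Total step count: 10. Longest linear sequence: 10 steps (1 to 18).

Steps most likely to fail:

Step 9 (the proposed new macrocyclisation). Risks are a sluggish ionisation of the allylic acetate by the hindered cinchona amine, oligomerisation competing with 14-ring closure, attack at the CH2 terminus instead of C1, and a facial mismatch between catalyst and substrate. The fallback uses known chemistry and closes the ring at a different bond; it sets out from 12 and comes back at 16. Silylation of 12 (Me3SiOTf, 2,6-lutidine, CH2Cl2, −78 °C) gives the C12 trimethylsilyl ether of diacetate 12 F6. An intermolecular Lewis-base-catalysed allylic alkylation of the Morita–Baylis–Hillman acetate, an established reaction class with enol silanes, is then run with excess 3-methyl-2-(trimethylsilyloxy)buta-1,3-diene F7 (made from 13 with Me3SiOTf and Et3N) and (DHQ)2PHAL or (DHQD)2PHAL (20 mol%; the one that gives F8 as drawn) in PhCF3 at 40 °C. This gives methyl (3S,6S)-6-[(2R,5S)-5-[(1R)-1-acetoxybut-3-en-1-yl]-5-methyloxolan-2-yl]-2-methylidene-3-(3-methyl-2-oxobut-3-en-1-yl)-6-(trimethylsilyloxy)heptanoate F8. Ring-closing metathesis of F8 (second-generation Hoveyda–Grubbs catalyst, toluene, 1 mM, 80 °C) forms the C4=C5 enone bond and gives 16, which the acid work-up of step 9 turns into 17.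

Step 4 (Shi epoxidation and cascade on a free aldehyde). The aldehyde may be partly oxidised by KHSO5, and the hydrate-initiated opening at C12 must outrun water attack at C8, which would lead to the trans-oxolane series. The fallback replaces the aldehyde by a carboxylic acid as initiator; it sets out from 6 and comes back at 8. Pinnick oxidation of 6 (NaClO2, NaH2PO4, 2-methylbut-2-ene, tBuOH/H2O) gives (4E,8E)-4,8-dimethyldodeca-4,8,11-trienoic acid F1. Shi epoxidation under the step 4 conditions gives (4R,5R,8R,9R)-4,5:8,9-diepoxy-4,8-dimethyldodec-11-enoic acid F2. Acidification to pH 3 and camphorsulfonic acid (cat.) in CH2Cl2 trigger lactonisation at C12 and oxolane closure, giving (5S)-5-[(2R,5S)-5-[(1R)-1-hydroxybut-3-en-1-yl]-5-methyloxolan-2-yl]-5-methyloxolan-2-one F3. Reduction with iBu2AlH (2.2 equiv, CH2Cl2, −78 °C) gives lactol 8.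

Step 5 (alkenylalane addition to a lactol). The aluminium lactolate may open slowly and the two free hydroxyls consume reagent. The fallback is an enolate aldol and Mannich-base elimination; it sets out from 8 and comes back at 11. The lithium enolate of methyl 3-(dimethylamino)propanoate (LiN(iPr)2, THF, −78 °C, 4 equiv) adds to the open form of 8 to give methyl (6S)-2-[(dimethylamino)methyl]-3,6-dihydroxy-6-[(2R,5S)-5-[(1R)-1-hydroxybut-3-en-1-yl]-5-methyloxolan-2-yl]heptanoate F4. MeI in MeOH gives the corresponding trimethylammonium iodide F5. DBU in CH2Cl2 eliminates trimethylamine and gives 11.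

Further compounds
F1 | step 4 | (4E,8E)-4,8-dimethyldodeca-4,8,11-trienoic acid | OC(=O)CC/C(C)=C/CC/C(C)=C/CC=C
F2 | step 4 | (4R,5R,8R,9R)-4,5:8,9-diepoxy-4,8-dimethyldodec-11-enoic acid | OC(=O)CC[C@@]1(C)O[C@@H]1CC[C@@]1(C)O[C@@H]1CC=C
F3 | step 4 | (5S)-5-[(2R,5S)-5-[(1R)-1-hydroxybut-3-en-1-yl]-5-methyloxolan-2-yl]-5-methyloxolan-2-one | O=C1CC[C@](C)(O1)[C@H]2CC[C@](C)(O2)[C@H](O)CC=C
F4 | step 5 | methyl (6S)-2-[(dimethylamino)methyl]-3,6-dihydroxy-6-[(2R,5S)-5-[(1R)-1-hydroxybut-3-en-1-yl]-5-methyloxolan-2-yl]heptanoate (epimers at C2 and C3) | COC(=O)C(CN(C)C)C(O)CC[C@](C)(O)[C@H]1CC[C@](C)(O1)[C@H](O)CC=C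
F5 | step 5 | trimethylammonium iodide of F4 | COC(=O)C(C[N+](C)(C)C)C(O)CC[C@](C)(O)[C@H]1CC[C@](C)(O1)[C@H](O)CC=C.[I-]
F6 | step 9 | methyl (6S)-3-acetoxy-6-[(2R,5S)-5-[(1R)-1-acetoxybut-3-en-1-yl]-5-methyloxolan-2-yl]-2-methylidene-6-(trimethylsilyloxy)heptanoate (both C3 epimers) | C=C(C(=O)OC)C(OC(C)=O)CC[C@](C)(O[Si](C)(C)C)[C@H]1CC[C@](C)(O1)[C@H](OC(C)=O)CC=C
F7 | step 9 | 3-methyl-2-(trimethylsilyloxy)buta-1,3-diene | C=C(O[Si](C)(C)C)C(C)=C
F8 | step 9 | methyl (3S,6S)-6-[(2R,5S)-5-[(1R)-1-acetoxybut-3-en-1-yl]-5-methyloxolan-2-yl]-2-methylidene-3-(3-methyl-2-oxobut-3-en-1-yl)-6-(trimethylsilyloxy)heptanoate | C=C(C(=O)OC)[C@H](CC(=O)C(C)=C)CC[C@](C)(O[Si](C)(C)C)[C@H]1CC[C@](C)(O1)[C@H](OC(C)=O)CC=C
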